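A ratio of two logarithms ties the two substrates of this flask together: the logarithm of the fraction of left-handed substrate still there, over the same logarithm for right-handed substrate.

| setting | ash | elm | flask |
|---|---|---|---|
| left-handed substrate | 0.30 M | 0.30 M | 0.30 M |
| right-handed substrate | 0.30 M | 0.30 M | 0.30 M |
| gas | 82 mM (held) | 82 mM (held) | 82 mM (held) |
| catalyst | 8.1 mol% | 12 mol% | 8.1 mol% |
| remark | the very flask that is asked about, followed so far | run made earlier |  |
| time |  |  | 20 min |

| run | time / min | left-handed product / % | right-handed product / % |
|---|---|---|---|
| ash | 0.833 | 4.6 | 1.9 |
| ash | 1.50 | 9.6 | 5.0 |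
| ash | 2.50 | 16.1 | 9.1 |
| ash | 3.00 | 19.2 | 10.3 |
| ash | 4.00 | 25.1 | 15.1 |
| elm | 4.00 | 28.2 | 17.2 |
| elm | 8.00 | 44.8 | 34.1 |
| elm | 12.0 | 49.5 | 44.1 |
| elm | 15.0 | 50.1 | 48.0 |
| elm | 20.0 | 49.9 | 50.0 |

(standard deviation of a reading: 0.3 percentage points)

1. excess of left-handed product over right-handed product in the product at 1.0 min
2. excess of left-handed product over right-handed product in the product at 20 min
3. part of the left-handed substrate and right-handed substrate charged together that has reacted at 20 min

- catalyst is single-handed; left-handed substrate and right-handed substrate are mirror images of each other, charged as a racemate, each of them at the stated concentration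
- at the start none of reagent is dissolved
- on the list of suspects stand: reagent + catalyst + left-handed substrate -> catalyst + left-handed product; reagent + catalyst + right-handed substrate -> catalyst + right-handed product; catalyst <-> dormant form; gas <-> reagent
- an excess is the difference of the two amounts in percent of their sum
- an excess is below zero if the other one leads

What do you carry forward from ash? That ratio, the selectivity factor, which reads 1.94 at 4.00 min: the relative rate of loss of left-handed substrate divided by that of right-handed substrate.

Why should it stay put while the rates change? Both suspected steps take reagent and catalyst, so whatever those two do falls on both substrates alike and drops out of the ratio. Elm, at another loading, reads 1.98 at 8.00 min.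

And the excess at 1.0 min? At equal amounts, as at the start, the two rates stand as s to one, so the excess at the start is s less one over s plus one, 32.0%, and I keep that for 1.0 min.

And at 20 min? The ratio ties the two leftovers together but tells no time, which is its weak spot. I replace the curve by a mean. In elm, right-handed substrate falls with a mean constant of 0.296 min⁻¹ from 8.00 min to 15.0 min. Scaled by loading, ash gets 0.200 min⁻¹. From the ash reading at 4.00 min, I reckon that this leaves 2.85% of the right-handed charge at 20 min. Raising that fraction to the power s gives the left-handed one, so the excess is 1.39% with 98.5% reacted.

What error does the mean make? Taken from 4.00 min, the elm constant is lower, 0.254 min⁻¹. Scaled the same way, it leaves 4.48%, an excess of 2.17% and 97.6% reacted. I commit to that span.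

The forecast, which reads the runs as “one constant selectivity throughout”, gives 32%, 1.8% and 98.1%; its excess at 20 min is higher than my first figure and lower than my second.

The flask gives 31.9%, 1.47% and 98.5%.

    reagent + catalyst + left-handed substrate → catalyst + left-handed product (k = 7.20 L² mol⁻² s⁻¹)
    reagent + catalyst + right-handed substrate → catalyst + right-handed product (k = 3.60 L² mol⁻² s⁻¹)
    catalyst ⇌ dormant form (K = 0.620, k = 0.0190 s⁻¹)
    gas ⇌ reagent, rate k4*(csat - [reagent]) (kL = 0.0200 s⁻¹)

In the flask at 20.0 min the half-life of right-handed substrate by its own step is 2.7 min, short against the 20 min of the run, and 3.0% of its charge stands beside 0.089% of the left-handed charge, a ratio of logarithms of 2.00. In the neighbour flask with 4.9 mol% of catalyst, the excess at 20.0 min is 5.36% and 1.3% of the left-handed charge is left; the ash reading of s turns that into 10.7% of the right-handed charge, and that flask holds 11%.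

(All runs are simulated from invented constants.)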